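The numbers in the tables stem from a simulated flask for substances that don't exist; the scatter is artificial.

Double product holds two reagent per starting material. A flask is therefore first measured by its equivalents n, the reagent charged as a fraction of the starting material charged.

the same everywhere: starting material 20 mM

| charge | reagent | remark | time |
|---|---|---|---|
| beta | 10 mM | run made earlier |  |
| epsilon | 32 mM | run made earlier |  |
| Wednesday's | 8.00 mM |  | 150 min |
| Monday's | 21.0 mM |  | 50 min |

| run | time / min | double product / % | starting material / % |
|---|---|---|---|
| beta | 4.00 | 0.4 | 35.3 |
| beta | 8.00 | 2.3 | 22.0 |
| beta | 15.0 | 4.3 | 20.0 |
| beta | 25.0 | 5.5 | 17.2 |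
| beta | 50.0 | 12.8 | 16.7 |
| epsilon | 10.0 | 18.6 | 10.4 |
| epsilon | 20.0 | 33.6 | 10.5 |
| epsilon | 30.0 | 43.6 | 7.1 |
| epsilon | 40.0 | 50.5 | 7.2 |
| epsilon | 50.0 | 55.3 | 8.9 |

(standard deviation of a reading: 1 percentage point)

- on the list of suspects stand: starting material + reagent -> single product + released group; reagent + single product -> double product + released group; starting material <-> dormant form

* the winner by amount of double product, in percent of the starting material charged; "neither" if no more than 2 percentage points parts them (Wednesday's / Monday's / neither)
* how much double product is there at the end, in percent of the starting material charged: Wednesday's
* how much double product is there at the end, in percent of the starting material charged: Monday's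

At its last reading, at 50.0 min, beta (n = 0.500) shows 12.8% double product, so 51.2% of its charged reagent stands there. This fraction, twice the double product over n, is the double share. Epsilon (n = 1.60) reads 69.1% at the same time. These readings show that one number is not enough: the share rises with n, and beta's double product is still climbing, from 5.5% to 12.8%.

My own reckoning gives Wednesday's (n = 0.400) beta's share, hence 10.2%. Monday's (n = 1.05) lies midway between beta and epsilon and stops at their time, so it takes their mean share, hence 31.6%.

The forecast gives 9% and 31%, each below this reckoning, and names Monday's: "Double product therefore depends on the reagent excess."

The flask gives 10.2% for Wednesday's and 33.3% for Monday's, so the winner is Monday's.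

    starting material + reagent → single product + released group (k = 5.80 L mol⁻¹ min⁻¹)
    reagent + single product → double product + released group (k = 3.80 L mol⁻¹ min⁻¹)
    starting material ⇌ dormant form (K = 2.90, k = 0.280 min⁻¹)

Wednesday's has come to rest: its limiting reagent is down to 0.410% of its charge, and after 1500 min double product still stands at 10.3%. Monday's has not: 16.9% of its reagent remains at 50 min, and after 500 min double product reaches 43.1%. The reading to watch at the end is the reagent left.

For a neighbour of Wednesday's charged with 14 mM of reagent (n = 0.700), beta's share gives 17.9%. The computed flask holds 24.0%, a double share of 68.6%.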